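The plan uses a difference between the two ring oxygens of the target's benzodioxane: O1, on C8a, is para to the C6 side chain, whereas O4, on C4a, is meta. With a nitrile at C6, only the O1 to C8a bond can form by ipso addition of an alkoxide, so the dioxane ring is cut there. The precursor is the isomeric, glycidol-derived benzodioxane 11, whose C8a holds the CH2 oxygen and whose ring carbon on O4 bears a threo aryl carbinol. One operation hands C8a to the carbinol oxygen, opens the old ring and closes the new one, both stereocentres being kept.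

Key step: step 7

Remarks on the chemistry (assumptions and corrections)
- Locants follow the target's ring in every benzodioxane: O1 is the oxygen on C8a (para to C6), O4 the oxygen on C4a (meta to C6).
- The ring carbon C3 of alcohol 11 is R, not S: the carbinol carbon outranks the ring CH2, so the geometry that is S in alcohol 6 is R in 7, 9, 10 and 11; 11 is the (3R), (R)-carbinol, threo isomer.
- The phenoxide is assumed to attack (R)-glycidyl tosylate at C1 with direct loss of tosylate, the usual course for glycidyl sulfonates.
- The exchange in step 7 is treated as reversible and near thermoneutral, so it is coupled to silylation of the primary alkoxide; the silyl ether then serves as protecting group and leaves with the MOM group in step 10.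
- The adduct of step 7 is a cage in which C3 and C8a are bridgeheads, so the carbinol arm must react from its axial conformer.
- Alcohol 6 is exposed to carbonate only: as a free alkoxide it could add to C8a by the path of step 7, which would interchange its two CH2–O arms and racemise it; this also offers a simple test of the ipso exchange before 11 is committed.

Step 1
Reactants: 1 4-bromo-2-methoxyphenol
Product: 2 4-bromo-2-methoxy-1-(methoxymethoxy)benzene
Conditions: MOMCl, i-Pr2NEt, CH2Cl2, 0 °C to rt
Reagents that add atoms: chloromethyl methyl ether (MOMCl), COCCl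
Why: Williamson-type O-alkylation of the phenol by the α-chloro ether should give the MOM acetal, which withstands magnesium, hydride, periodinane and alkoxide and is removed by aqueous acid in step 10.

Step 2
Reactants: 3 3,4-dihydroxybenzonitrile; 4 (R)-glycidyl tosylate [(2R)-oxiran-2-ylmethyl 4-methylbenzenesulfonate]
Product: 6 (3S)-3-(hydroxymethyl)-2,3-dihydro-1,4-benzodioxine-6-carbonitrile, via para-O-glycidyl ether 5 (not isolated)
Conditions: K2CO3 (1.1 equiv), DMF, 25–40 °C; then K2CO3 (1 equiv), 70 °C
Reagents that add atoms: none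
Why: The 4-OH, para to the nitrile, is the more acidic phenol, so its phenoxide is the one formed by the first equivalent of carbonate and displaces tosylate at C1 of 4 (Williamson SN2, stereocentre untouched); the 3-phenoxide then opens the epoxide of 5 at its inner carbon (6-exo-tet SN2, inversion), which sets the S centre of 6 and places the CH2 on the C8a oxygen and the CH on the C4a oxygen.

Step 3
Reactants: 6 (3S)-3-(hydroxymethyl)-2,3-dihydro-1,4-benzodioxine-6-carbonitrile
Product: 7 (3R)-3-formyl-2,3-dihydro-1,4-benzodioxine-6-carbonitrile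
Conditions: Dess–Martin periodinane, CH2Cl2, 0 °C to rt; used at once without chromatography
Reagents that add atoms: none
Why: Dess–Martin oxidation of the primary alcohol runs without base, so the enolisable stereocentre next to the formyl group, the nitrile and the ring should all survive; the descriptor becomes R only because the formyl carbon now outranks the ring CH2.

Step 4
Reactants: 2 4-bromo-2-methoxy-1-(methoxymethoxy)benzene; 7 (3R)-3-formyl-2,3-dihydro-1,4-benzodioxine-6-carbonitrile
Product: 9 (3R)-3-{hydroxy[3-methoxy-4-(methoxymethoxy)phenyl]methyl}-2,3-dihydro-1,4-benzodioxine-6-carbonitrile (both carbinol epimers), via arylmagnesium bromide 8 (not isolated)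
Conditions: 2, Mg turnings, I2 (cat.), THF, 40 °C; then 7, THF, −78 °C; aq. NH4Cl
Reagents that add atoms: none
Why: Grignard addition to the aldehyde at −78 °C should outrun both attack on the aryl nitrile and enolisation, and the configuration of the new carbinol is irrelevant because step 5 removes it.

Step 5
Reactants: 9 (3R)-3-{hydroxy[3-methoxy-4-(methoxymethoxy)phenyl]methyl}-2,3-dihydro-1,4-benzodioxine-6-carbonitrile (both carbinol epimers)
Product: 10 (3R)-3-[3-methoxy-4-(methoxymethoxy)benzoyl]-2,3-dihydro-1,4-benzodioxine-6-carbonitrile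
Conditions: Dess–Martin periodinane, CH2Cl2, 0 °C to rt; used at once without chromatography
Reagents that add atoms: none
Why: Dess–Martin oxidation of the secondary benzylic alcohol converges both epimers on one aryl ketone under base-free conditions, which is important because the proton at C3 is now acidic and the aryloxide on C2 could leave by β-elimination.

Step 6
Reactants: 10 (3R)-3-[3-methoxy-4-(methoxymethoxy)benzoyl]-2,3-dihydro-1,4-benzodioxine-6-carbonitrile
Product: 11 (3R)-3-{(R)-hydroxy[3-methoxy-4-(methoxymethoxy)phenyl]methyl}-2,3-dihydro-1,4-benzodioxine-6-carbonitrile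
Conditions: (R)-2-methyl-CBS-oxazaborolidine (20 mol %), BH3·SMe2, THF, −20 °C; then MeOH
Reagents that add atoms: none
Why: Corey–Bakshi–Shibata reduction: with the aryl group as the larger carbonyl substituent the (R)-oxazaborolidine–borane complex should deliver hydride to the face that gives the (R)-carbinol, the same face favoured by Felkin–Anh control from the C3 oxygen (threo), while the base-free medium leaves the neighbouring stereocentre and the nitrile alone.

Step 7
Reactants: 11 (3R)-3-{(R)-hydroxy[3-methoxy-4-(methoxymethoxy)phenyl]methyl}-2,3-dihydro-1,4-benzodioxine-6-carbonitrile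
Product: 15 (2R,3R)-2-[3-methoxy-4-(methoxymethoxy)phenyl]-3-({[tri(propan-2-yl)silyl]oxy}methyl)-2,3-dihydro-1,4-benzodioxine-6-carbonitrile, via potassium alkoxide 12 (not isolated), via spiro Meisenheimer adduct 13 (not isolated), via rearranged potassium alkoxide 14 (not isolated)
Conditions: KH (1.05 equiv), 18-crown-6 (1.1 equiv), THF–DMPU, 0 °C then 50–70 °C; i-Pr3SiCl (1.2 equiv) added slowly at the same temperature
Reagents that add atoms: chlorotri(propan-2-yl)silane (i-Pr3SiCl), CC(C)[Si](Cl)(C(C)C)C(C)C
Why: Proposed new method: from the conformer of alkoxide 12 with the carbinol arm axial on C3, the oxygen adds ipso to C8a to give adduct 13, a cage with C3 and C8a as bridgeheads whose negative charge is delocalised into the C6 nitrile para to C8a; expulsion of the CH2–O oxygen from C8a then gives 14, in which the former carbinol oxygen is O1. The closest known reaction type is the base-mediated O-to-O Smiles rearrangement of 2-(aryloxy)alkanols on arenes with a para nitro or cyano group (alkoxide-for-alkoxide SNAr), whereas a switch between two fused dioxane rings by this path is not known. The new dioxane ring (O1, C2, C3, O4, C4a, C8a) is closed by 6-exo-trig attack of the alkoxide on the arene carbon (ring O–CH(Ar)–C3–CH2–O–C8a in 13), followed by loss of the old ring oxygen from the same carbon. No stereocentre is created: both C(sp3)–O bonds stay intact, so the (R)-carbinol carbon becomes C2 and the ring carbon stays C3 with unchanged geometry, and the threo alcohol can only give the trans (2R,3R) ring. The step needs site selectivity between the two aryl–oxygen bonds, and the nitrile secures it, because attack at C8a (para) gives a stabilised adduct and attack at C4a (meta) gives none. Since the exchange is reversible, the unhindered primary alkoxide 14 is silylated as it forms while the hindered benzylic alkoxide 12 keeps equilibrating (Curtin–Hammett control), which should draw the material through to 15.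

Step 8
Reactants: 15 (2R,3R)-2-[3-methoxy-4-(methoxymethoxy)phenyl]-3-({[tri(propan-2-yl)silyl]oxy}methyl)-2,3-dihydro-1,4-benzodioxine-6-carbonitrile
Product: 17 (2R,3R)-2-[3-methoxy-4-(methoxymethoxy)phenyl]-3-({[tri(propan-2-yl)silyl]oxy}methyl)-2,3-dihydro-1,4-benzodioxine-6-carbaldehyde, via N-aluminio aldimine 16 (not isolated)
Conditions: i-Bu2AlH (1.3 equiv), CH2Cl2, −78 to 0 °C; then aq. KNaC4H4O6, 10% aq. citric acid, rt
Reagents that add atoms: water, O
Why: Partial reduction of the aryl nitrile: one hydride from i-Bu2AlH gives the N-aluminio aldimine 16, which is not reduced further at low temperature and is hydrolysed to the aldehyde on work-up, while the aryl ethers, the acetal and the silyl ether are inert.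

Step 9
Reactants: 17 (2R,3R)-2-[3-methoxy-4-(methoxymethoxy)phenyl]-3-({[tri(propan-2-yl)silyl]oxy}methyl)-2,3-dihydro-1,4-benzodioxine-6-carbaldehyde
Product: 19 (2E)-3-[(2R,3R)-2-[3-methoxy-4-(methoxymethoxy)phenyl]-3-({[tri(propan-2-yl)silyl]oxy}methyl)-2,3-dihydro-1,4-benzodioxin-6-yl]prop-2-enoic acid, via arylidenemalonic acid 18 (not isolated)
Conditions: malonic acid (3 equiv), piperidine (cat.), pyridine, 85 °C
Reagents that add atoms: malonic acid, OC(=O)CC(=O)O
Why: Knoevenagel condensation in the Doebner modification: the arylidenemalonic acid 18 loses CO2 in hot pyridine and gives the (E)-acrylic acid, the more stable alkene geometry, under weakly basic conditions that touch neither protecting group nor stereocentre.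

Step 10
Reactants: 19 (2E)-3-[(2R,3R)-2-[3-methoxy-4-(methoxymethoxy)phenyl]-3-({[tri(propan-2-yl)silyl]oxy}methyl)-2,3-dihydro-1,4-benzodioxin-6-yl]prop-2-enoic acid
Product: 20 (2E)-3-[(2R,3R)-2-(4-hydroxy-3-methoxyphenyl)-3-(hydroxymethyl)-2,3-dihydro-1,4-benzodioxin-6-yl]prop-2-enoic acid (CNP0187155.2)
Conditions: 3 M aq. HCl, THF, 45 °C
Reagents that add atoms: none
Why: Aqueous acid hydrolyses the MOM acetal and the primary silyl ether in one operation, the alcohol-free medium avoids esterification of the acid, and the benzylic C2–O1 bond is not expected to ionise under conditions this mild, so the trans (2R,3R) ring should be retained.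

Compound list
1 | 4-bromo-2-methoxyphenol | COc1cc(Br)ccc1O | starting material
2 | 4-bromo-2-methoxy-1-(methoxymethoxy)benzene | COCOc1ccc(Br)cc1OC | intermediate
3 | 3,4-dihydroxybenzonitrile | N#Cc1ccc(O)c(O)c1 | starting material
4 | (R)-glycidyl tosylate, (2R)-oxiran-2-ylmethyl 4-methylbenzenesulfonate | Cc1ccc(cc1)S(=O)(=O)OC[C@H]1CO1 | starting material
5 | 3-hydroxy-4-{[(2R)-oxiran-2-yl]methoxy}benzonitrile | N#Cc1ccc(OC[C@H]2CO2)c(O)c1 | intermediate (not isolated)
6 | (3S)-3-(hydroxymethyl)-2,3-dihydro-1,4-benzodioxine-6-carbonitrile | OC[C@H]1COc2ccc(C#N)cc2O1 | intermediate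
7 | (3R)-3-formyl-2,3-dihydro-1,4-benzodioxine-6-carbonitrile | O=C[C@H]1COc2ccc(C#N)cc2O1 | intermediate
8 | [3-methoxy-4-(methoxymethoxy)phenyl]magnesium bromide | COCOc1ccc([Mg]Br)cc1OC | intermediate (not isolated)
9 | (3R)-3-{hydroxy[3-methoxy-4-(methoxymethoxy)phenyl]methyl}-2,3-dihydro-1,4-benzodioxine-6-carbonitrile, both carbinol epimers | COCOc1ccc(C(O)[C@H]2COc3ccc(C#N)cc3O2)cc1OC | intermediate
10 | (3R)-3-[3-methoxy-4-(methoxymethoxy)benzoyl]-2,3-dihydro-1,4-benzodioxine-6-carbonitrile | COCOc1ccc(C(=O)[C@H]2COc3ccc(C#N)cc3O2)cc1OC | intermediate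
11 | (3R)-3-{(R)-hydroxy[3-methoxy-4-(methoxymethoxy)phenyl]methyl}-2,3-dihydro-1,4-benzodioxine-6-carbonitrile (precursor of the key step) | COCOc1ccc([C@@H](O)[C@H]2COc3ccc(C#N)cc3O2)cc1OC | intermediate
12 | potassium alkoxide of 11 | COCOc1ccc([C@@H]([O-])[C@H]2COc3ccc(C#N)cc3O2)cc1OC.[K+] | intermediate (not isolated)
13 | potassium salt of the spiro Meisenheimer adduct (6-cyanocyclohexadienide, spiro at C8a, trioxabicyclo[2.2.2]octane cage with bridgeheads C3 and C8a) | N#C[C-]1C=C[C@@]23OC[C@@H](OC2=C1)[C@@H](c4ccc(OCOC)c(OC)c4)O3.[K+] | intermediate (not isolated)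
14 | potassium alkoxide of (2R,3R)-3-(hydroxymethyl)-2-[3-methoxy-4-(methoxymethoxy)phenyl]-2,3-dihydro-1,4-benzodioxine-6-carbonitrile | COCOc1ccc([C@H]2Oc3ccc(C#N)cc3O[C@@H]2C[O-])cc1OC.[K+] | intermediate (not isolated)
15 | (2R,3R)-2-[3-methoxy-4-(methoxymethoxy)phenyl]-3-({[tri(propan-2-yl)silyl]oxy}methyl)-2,3-dihydro-1,4-benzodioxine-6-carbonitrile (product of the key step) | COCOc1ccc([C@H]2Oc3ccc(C#N)cc3O[C@@H]2CO[Si](C(C)C)(C(C)C)C(C)C)cc1OC | intermediate
16 | N-(diisobutylaluminio) aldimine of 17 | COCOc1ccc([C@H]2Oc3ccc(C=N[Al](CC(C)C)CC(C)C)cc3O[C@@H]2CO[Si](C(C)C)(C(C)C)C(C)C)cc1OC | intermediate (not isolated)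
17 | (2R,3R)-2-[3-methoxy-4-(methoxymethoxy)phenyl]-3-({[tri(propan-2-yl)silyl]oxy}methyl)-2,3-dihydro-1,4-benzodioxine-6-carbaldehyde | COCOc1ccc([C@H]2Oc3ccc(C=O)cc3O[C@@H]2CO[Si](C(C)C)(C(C)C)C(C)C)cc1OC | intermediate
18 | 2-{[(2R,3R)-2-[3-methoxy-4-(methoxymethoxy)phenyl]-3-({[tri(propan-2-yl)silyl]oxy}methyl)-2,3-dihydro-1,4-benzodioxin-6-yl]methylidene}propanedioic acid | COCOc1ccc([C@H]2Oc3ccc(C=C(C(=O)O)C(=O)O)cc3O[C@@H]2CO[Si](C(C)C)(C(C)C)C(C)C)cc1OC | intermediate (not isolated)
19 | (2E)-3-[(2R,3R)-2-[3-methoxy-4-(methoxymethoxy)phenyl]-3-({[tri(propan-2-yl)silyl]oxy}methyl)-2,3-dihydro-1,4-benzodioxin-6-yl]prop-2-enoic acid | COCOc1ccc([C@H]2Oc3ccc(/C=C/C(=O)O)cc3O[C@@H]2CO[Si](C(C)C)(C(C)C)C(C)C)cc1OC | intermediate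
20 | (2E)-3-[(2R,3R)-2-(4-hydroxy-3-methoxyphenyl)-3-(hydroxymethyl)-2,3-dihydro-1,4-benzodioxin-6-yl]prop-2-enoic acid | COc1cc([C@H]2Oc3ccc(/C=C/C(=O)O)cc3O[C@@H]2CO)ccc1O | target

Total step count: 10
Longest linear sequence: 9 steps (3 to 20, steps 2 to 10)

Steps most likely to fail

Risk 1, step 7. The ipso addition may be too slow with a single nitrile as acceptor, or the exchange may stall as a mixture while the silyl chloride caps unrearranged alkoxide. At the temperature needed the alkoxide may also displace the neighbouring aryloxide at C3 (oxirane formation) or fragment. The fallback makes the same O1–C8a bond by an ordinary fluoride SNAr on an open-chain threo ether; it sets out from the arylmagnesium bromide 8 and comes back at 15. Reagent 8 is quenched with DMF to give 3-methoxy-4-(methoxymethoxy)benzaldehyde F1. Commercial 4-fluoro-3-hydroxybenzonitrile is O-alkylated (K2CO3, NaI, acetone) with commercial (4S)-4-benzyl-3-(chloroacetyl)-1,3-oxazolidin-2-one to give the aryloxyacetyl imide F2. The boron enolate of F2 (Bu2BOTf, i-Pr2NEt, CH2Cl2, −78 °C) should add to F1 in the Evans syn sense and give the (2S,3R)-aldol imide F3. LiBH4 (THF, 0 °C) removes the auxiliary and should give the threo (1R,2R)-diol F4. i-Pr3SiCl with imidazole silylates the primary hydroxyl and gives the silyl ether F5. KOC(CH3)3 in THF at 0 °C then lets the benzylic alkoxide displace the fluoride para to the nitrile, with both stereocentres untouched, which gives 15.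

Risk 2, step 4. The stereocentre next to the formyl group may lose configuration by enolisation on handling or under the basic reagent, and the Grignard reagent may attack the nitrile. The fallback passes through the acid oxidation level; it sets out from alcohol 6 and comes back at ketone 10, replacing steps 3 to 5. Alcohol 6 is oxidised (TEMPO cat., PhI(OAc)2, MeCN–water) to the configurationally robust (2R)-7-cyano-2,3-dihydro-1,4-benzodioxine-2-carboxylic acid F6. Coupling with N,O-dimethylhydroxylamine hydrochloride (EDC·HCl, HOBt, N-methylmorpholine, CH2Cl2, 0 °C) gives the Weinreb amide F7. Reagent 8 should add once at −20 °C to give a magnesium chelate that neither enolises nor adds a second time, and a cold acidic quench releases 10.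

Risk 3, step 6. Hydride delivery may show poor facial selectivity, because the branched, oxygen-bearing carbon competes with the aryl group as the larger substituent, or the centre next to the carbonyl may epimerise before reduction. Either failure gives the erythro alcohol and from it the cis ring. The fallback sets the carbinol during carbon–carbon bond formation and bypasses the ketone; it sets out from aldehyde 7 and comes back at 11. Aldehyde 7 is precomplexed with MgBr2·OEt2 in CH2Cl2 at −78 °C and treated with 8. Attack on the five-membered chelate between the formyl oxygen and O4 from the face of the C3 hydrogen (Cram chelate control) should give the threo (R)-carbinol 11 directly. The minor erythro epimer is removed by chromatography or recycled through 10; no compound outside the list is made (F0).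

Further compounds
F1 | step 7 | 3-methoxy-4-(methoxymethoxy)benzaldehyde | COCOc1ccc(C=O)cc1OC
F2 | step 7 | (4S)-4-benzyl-3-[(5-cyano-2-fluorophenoxy)acetyl]-1,3-oxazolidin-2-one | N#Cc1ccc(F)c(OCC(=O)N2[C@@H](Cc3ccccc3)COC2=O)c1
F3 | step 7 | (4S)-4-benzyl-3-{(2S,3R)-2-(5-cyano-2-fluorophenoxy)-3-hydroxy-3-[3-methoxy-4-(methoxymethoxy)phenyl]propanoyl}-1,3-oxazolidin-2-one | COCOc1ccc([C@@H](O)[C@H](Oc2cc(C#N)ccc2F)C(=O)N2[C@@H](Cc3ccccc3)COC2=O)cc1OC
F4 | step 7 | 3-{[(1R,2R)-1,3-dihydroxy-1-[3-methoxy-4-(methoxymethoxy)phenyl]propan-2-yl]oxy}-4-fluorobenzonitrile | COCOc1ccc([C@@H](O)[C@H](Oc2cc(C#N)ccc2F)CO)cc1OC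
F5 | step 7 | 4-fluoro-3-{[(1R,2R)-1-hydroxy-1-[3-methoxy-4-(methoxymethoxy)phenyl]-3-{[tri(propan-2-yl)silyl]oxy}propan-2-yl]oxy}benzonitrile | COCOc1ccc([C@@H](O)[C@H](Oc2cc(C#N)ccc2F)CO[Si](C(C)C)(C(C)C)C(C)C)cc1OC
F6 | step 4 | (2R)-7-cyano-2,3-dihydro-1,4-benzodioxine-2-carboxylic acid | OC(=O)[C@H]1COc2ccc(C#N)cc2O1
F7 | step 4 | (2R)-7-cyano-N-methoxy-N-methyl-2,3-dihydro-1,4-benzodioxine-2-carboxamide | CON(C)C(=O)[C@H]1COc2ccc(C#N)cc2O1
F0 | step 6 | none | none
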